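**Retrosynthetic overview**

1. The cyclopentenone ring (C1″–C5″ of the 2‑amino‑3‑hydroxycyclopent‑2‑enone unit) is closed last, by a base‑induced transannular N→C acyl shift that contracts an N‑trienoyl piperidine‑2,5‑dione to the 2‑acylaminocyclopentane‑1,3‑dione. Enabling feature: C2″ carries the amide nitrogen and lies between the two ring carbonyl carbons C1″ and C3″, so moving the C1″ carbonyl from C2″ onto N gives a six‑membered imide whose N–CH2–C(=O) methylene is acidic.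
2. The all‑E triene is cut at C8–C9: Stille coupling of a core (E)‑vinylstannane with a (2E,4E)‑5‑bromopentadienoyl imide.
3. Core: the C2–N enamide bond comes from Cu‑catalysed amidation of an α‑iodoenone with the side‑chain amide; the cis C4/C5 diol comes from a catalytic desymmetrising acetalisation/oxa‑Michael cascade on an achiral 4‑alkynyl p‑quinol, which sets both stereocentres in one event.
4. Side chain: Evans methylation sets C6′; two Wittig olefinations build the (2E,4E)‑diene.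
5. Ring order: the carbocycle is bought (quinone monoketal); a temporary dioxolane is made in step 9 and removed in step 13; the lactam ring is bought; the cyclopentenone ring is closed last in step 24.

Key step: step 24

Remark 1: the enantiomer of TRIP giving the (3aS,7aS) series is used as the catalyst in step 9.
Remark 2: 5‑hydroxypiperidin‑2‑one 27 is used as the racemate; 28–30 are racemic and this centre is removed in step 22.

**Route**

Step 1
Reactants: 1 (R)‑4‑benzyloxazolidin‑2‑one; 2 hexanoyl chloride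
Product: 3 (R)‑4‑benzyl‑3‑hexanoyloxazolidin‑2‑one
Conditions: n‑BuLi, THF, −78 °C; then 2, −78 → 0 °C
Reagents that add atoms: none
Why: N‑acylation of the lithiated oxazolidinone by the acid chloride is the standard entry to Evans imides.

Step 2
Reactants: 3 (R)‑4‑benzyl‑3‑hexanoyloxazolidin‑2‑one
Product: 4 (R)‑4‑benzyl‑3‑[(2R)‑2‑methylhexanoyl]oxazolidin‑2‑one
Conditions: NaHMDS, THF, −78 °C; MeI, −78 °C
Reagents that add atoms: iodomethane, CI
Why: Evans asymmetric alkylation, in which the chelated (Z)‑sodium enolate is methylated on the face opposite the benzyl group and so sets the (2R) centre (C6′ of the target).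

Step 3
Reactants: 4 (R)‑4‑benzyl‑3‑[(2R)‑2‑methylhexanoyl]oxazolidin‑2‑one
Product: 5 (R)‑2‑methylhexan‑1‑ol
Conditions: LiBH4, MeOH (1 equiv), THF, 0 °C
Reagents that add atoms: none
Why: Reductive cleavage of the imide by LiBH4 gives the primary alcohol without touching the α‑stereocentre and returns the auxiliary.

Step 4
Reactants: 5 (R)‑2‑methylhexan‑1‑ol
Product: 7 ethyl (2E,4R)‑2,4‑dimethyloct‑2‑enoate, via (R)‑2‑methylhexanal 6 (not isolated)
Conditions: Dess–Martin periodinane, CH2Cl2, 0 °C → rt; then Ph3P=C(Me)CO2Et, rt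
Reagents that add atoms: ethyl 2‑(triphenylphosphoranylidene)propanoate, CCOC(=O)C(C)=P(c1ccccc1)(c1ccccc1)c1ccccc1
Why: Dess–Martin oxidation and in situ Wittig olefination with the stabilised α‑methyl ylide should give the (E)‑trisubstituted enoate before the α‑chiral aldehyde can epimerise.

Step 5
Reactants: 7 ethyl (2E,4R)‑2,4‑dimethyloct‑2‑enoate
Product: 8 (2E,4R)‑2,4‑dimethyloct‑2‑en‑1‑ol
Conditions: DIBAL‑H, CH2Cl2, −78 °C; Rochelle salt work‑up
Reagents that add atoms: none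
Why: DIBAL‑H 1,2‑reduction of the enoate gives the allylic alcohol with the alkene geometry unchanged.

Step 6
Reactants: 8 (2E,4R)‑2,4‑dimethyloct‑2‑en‑1‑ol
Product: 10 ethyl (2E,4E,6R)‑2,4,6‑trimethyldeca‑2,4‑dienoate, via (2E,4R)‑2,4‑dimethyloct‑2‑enal 9 (not isolated)
Conditions: MnO2, Ph3P=C(Me)CO2Et, toluene, 80 °C
Reagents that add atoms: ethyl 2‑(triphenylphosphoranylidene)propanoate, CCOC(=O)C(C)=P(c1ccccc1)(c1ccccc1)c1ccccc1
Why: Tandem allylic oxidation/Wittig olefination, in which the stabilised ylide traps the enal as the (E)‑alkene and so gives the (2E,4E)‑diene.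

Step 7
Reactants: 10 ethyl (2E,4E,6R)‑2,4,6‑trimethyldeca‑2,4‑dienoate
Product: 11 (2E,4E,6R)‑2,4,6‑trimethyldeca‑2,4‑dienamide
Conditions: AlMe3, NH4Cl, toluene, 0 °C → 50 °C; dil. HCl work‑up
Reagents that add atoms: ammonium chloride, [NH4+].[Cl-]
Why: Aluminium amide aminolysis (Weinreb type) converts the hindered conjugated ester directly into the primary amide without disturbing the diene.

Step 8
Reactants: 12 4,4‑dimethoxycyclohexa‑2,5‑dien‑1‑one; 13 ethynyltrimethylsilane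
Product: 15 4‑hydroxy‑4‑[(trimethylsilyl)ethynyl]cyclohexa‑2,5‑dien‑1‑one, via ketal carbinol 14 (not isolated)
Conditions: 13, n‑BuLi, THF, −78 °C; 12, −78 °C; then 1 M aq. HCl, 0 °C → rt
Reagents that add atoms: none
Why: 1,2‑Addition of the lithium acetylide to the quinone monoketal carbonyl, followed by acid hydrolysis of the dimethyl ketal in the work‑up, gives the symmetric p‑quinol.

Step 9
Reactants: 15 4‑hydroxy‑4‑[(trimethylsilyl)ethynyl]cyclohexa‑2,5‑dien‑1‑one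
Product: 16 (2R,3aS,7aS)‑2‑isopropyl‑7a‑[(trimethylsilyl)ethynyl]‑3a,7a‑dihydro‑1,3‑benzodioxol‑5(4H)‑one
Conditions: isobutyraldehyde (3 equiv), TRIP (5 mol%, antipode that gives 16), 4 Å MS, toluene, rt
Reagents that add atoms: isobutyraldehyde, CC(C)C=O
Why: Chiral phosphoric acid‑catalysed hemiacetal formation at the tertiary hydroxyl and intramolecular oxa‑Michael addition (a known desymmetrising cascade of p‑quinols) in which the catalyst selects one enantiotopic enone arm, so that C4 and C5 (target numbering) arise together, the five‑membered tether forcing the cis fusion and the isopropyl group taking the exo position.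

Step 10
Reactants: 16 (2R,3aS,7aS)‑2‑isopropyl‑7a‑[(trimethylsilyl)ethynyl]‑3a,7a‑dihydro‑1,3‑benzodioxol‑5(4H)‑one
Product: 17 (2R,3aS,7aS)‑6‑iodo‑2‑isopropyl‑7a‑[(trimethylsilyl)ethynyl]‑3a,7a‑dihydro‑1,3‑benzodioxol‑5(4H)‑one
Conditions: I2, pyridine/CH2Cl2 (1:1), 0 °C → rt
Reagents that add atoms: iodine, II
Why: α‑Iodination of the enone by the pyridine addition/iodination/elimination sequence (Baylis–Hillman‑type) places iodine on the only enone α‑carbon, the future C2.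

Step 11
Reactants: 17 (2R,3aS,7aS)‑6‑iodo‑2‑isopropyl‑7a‑[(trimethylsilyl)ethynyl]‑3a,7a‑dihydro‑1,3‑benzodioxol‑5(4H)‑one; 11 (2E,4E,6R)‑2,4,6‑trimethyldeca‑2,4‑dienamide
Product: 18 (2E,4E,6R)‑N‑[(2R,3aS,7aS)‑2‑isopropyl‑5‑oxo‑7a‑[(trimethylsilyl)ethynyl]‑3a,4,5,7a‑tetrahydro‑1,3‑benzodioxol‑6‑yl]‑2,4,6‑trimethyldeca‑2,4‑dienamide
Conditions: CuI (10 mol%), N,N′‑dimethylethylenediamine (20 mol%), Cs2CO3 (1.5 equiv), THF, 50 °C
Reagents that add atoms: none
Why: Goldberg‑type copper/diamine amidation of the activated vinyl iodide by the primary amide forms the C2–N enamide bond, and any retro‑oxa‑Michael opening of the acetal is reversible and stereochemically harmless because C4 stays stereogenic.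

Step 12
Reactants: 18 (2E,4E,6R)‑N‑[(2R,3aS,7aS)‑2‑isopropyl‑5‑oxo‑7a‑[(trimethylsilyl)ethynyl]‑3a,4,5,7a‑tetrahydro‑1,3‑benzodioxol‑6‑yl]‑2,4,6‑trimethyldeca‑2,4‑dienamide
Product: 19 (2E,4E,6R)‑N‑[(2R,3aS,7aS)‑7a‑ethynyl‑2‑isopropyl‑5‑oxo‑3a,4,5,7a‑tetrahydro‑1,3‑benzodioxol‑6‑yl]‑2,4,6‑trimethyldeca‑2,4‑dienamide
Conditions: TBAF (1.1 equiv), AcOH (1.1 equiv), THF, 0 °C
Reagents that add atoms: none
Why: Fluoride‑mediated protodesilylation of the alkynylsilane, buffered with acetic acid so that the β‑alkoxy ketone is not exposed to free base.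

Step 13
Reactants: 19 (2E,4E,6R)‑N‑[(2R,3aS,7aS)‑7a‑ethynyl‑2‑isopropyl‑5‑oxo‑3a,4,5,7a‑tetrahydro‑1,3‑benzodioxol‑6‑yl]‑2,4,6‑trimethyldeca‑2,4‑dienamide
Product: 20 (2E,4E,6R)‑N‑[(3S,4S)‑3‑ethynyl‑3,4‑dihydroxy‑6‑oxocyclohex‑1‑en‑1‑yl]‑2,4,6‑trimethyldeca‑2,4‑dienamide (cis‑diol)
Conditions: TFA/H2O (4:1), 0 °C → rt
Reagents that add atoms: none
Why: Acid hydrolysis of the alkylidene acetal proceeds through the oxocarbenium ion at the former aldehyde carbon, so the C–O bonds at C4 and C5 are not broken and both centres are retained.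

Step 14
Reactants: 20 (2E,4E,6R)‑N‑[(3S,4S)‑3‑ethynyl‑3,4‑dihydroxy‑6‑oxocyclohex‑1‑en‑1‑yl]‑2,4,6‑trimethyldeca‑2,4‑dienamide
Product: 21 (2E,4E,6R)‑N‑[(3S,4S)‑3‑ethynyl‑6‑oxo‑3,4‑bis(triethylsilyloxy)cyclohex‑1‑en‑1‑yl]‑2,4,6‑trimethyldeca‑2,4‑dienamide
Conditions: TESOTf (2.5 equiv), 2,6‑lutidine, CH2Cl2, −78 → 0 °C
Reagents that add atoms: triethylsilyl trifluoromethanesulfonate, CC[Si](CC)(CC)OS(=O)(=O)C(F)(F)F
Why: The silyl triflate silylates both the secondary and the hindered tertiary hydroxyl, giving fluoride‑labile protection for the base step to come.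

Step 15
Reactants: 21 (2E,4E,6R)‑N‑[(3S,4S)‑3‑ethynyl‑6‑oxo‑3,4‑bis(triethylsilyloxy)cyclohex‑1‑en‑1‑yl]‑2,4,6‑trimethyldeca‑2,4‑dienamide
Product: 22 (2E,4E,6R)‑N‑[(3S,4S)‑6‑oxo‑3,4‑bis(triethylsilyloxy)‑3‑[(E)‑2‑(tributylstannyl)vinyl]cyclohex‑1‑en‑1‑yl]‑2,4,6‑trimethyldeca‑2,4‑dienamide
Conditions: Bu3SnH, PdCl2(PPh3)2 (3 mol%), THF, 0 °C → rt
Reagents that add atoms: tributyltin hydride, CCCC[SnH](CCCC)CCCC
Why: Pd‑catalysed syn‑hydrostannation of the terminal alkyne places tin on the terminal carbon, away from the quaternary silyloxy centre, and so gives the (E)‑vinylstannane faster than any reduction of the hindered enone.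

Step 16
Reactants: 23 glutaconaldehyde potassium salt
Product: 24 (2E,4E)‑5‑bromopenta‑2,4‑dienal
Conditions: Ph3P·Br2, CH2Cl2, 0 °C → rt
Reagents that add atoms: dibromotriphenylphosphorane, BrP(Br)(c1ccccc1)(c1ccccc1)c1ccccc1
Why: O‑Phosphonium activation of the dienolate and addition–elimination by bromide (vinylic substitution) gives the thermodynamically preferred (E,E)‑bromodienal.

Step 17
Reactants: 24 (2E,4E)‑5‑bromopenta‑2,4‑dienal
Product: 25 (2E,4E)‑5‑bromopenta‑2,4‑dienoic acid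
Conditions: NaClO2, NaH2PO4, 2‑methylbut‑2‑ene, t‑BuOH/H2O, 0 °C → rt
Reagents that add atoms: sodium chlorite, [Na+].[O-]Cl=O
Why: Pinnick oxidation converts the conjugated aldehyde into the acid without touching the diene or the vinyl bromide.

Step 18
Reactants: 25 (2E,4E)‑5‑bromopenta‑2,4‑dienoic acid
Product: 26 (2E,4E)‑5‑bromopenta‑2,4‑dienoyl chloride (used crude)
Conditions: (COCl)2, DMF (cat.), CH2Cl2, 0 °C → rt
Reagents that add atoms: oxalyl chloride, ClC(=O)C(Cl)=O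
Why: Vilsmeier‑catalysed acid chloride formation under neutral conditions keeps the diene geometry.

Step 19
Reactants: 27 5‑hydroxypiperidin‑2‑one (racemic)
Product: 28 5‑(triethylsilyloxy)piperidin‑2‑one (racemic)
Conditions: TESCl, imidazole, DMF, rt
Reagents that add atoms: chlorotriethylsilane, CC[Si](Cl)(CC)CC
Why: The alcohol is far more nucleophilic than the lactam N–H, so O‑silylation is selective.

Step 20
Reactants: 28 5‑(triethylsilyloxy)piperidin‑2‑one; 26 (2E,4E)‑5‑bromopenta‑2,4‑dienoyl chloride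
Product: 29 1‑[(2E,4E)‑5‑bromopenta‑2,4‑dienoyl]‑5‑(triethylsilyloxy)piperidin‑2‑one (racemic)
Conditions: n‑BuLi, THF, −78 °C; then 26, −78 → −20 °C
Reagents that add atoms: none
Why: N‑Acylation of the lithiated lactam by the acid chloride is the standard route to N‑acyl lactams (imides).

Step 21
Reactants: 29 1‑[(2E,4E)‑5‑bromopenta‑2,4‑dienoyl]‑5‑(triethylsilyloxy)piperidin‑2‑one
Product: 30 1‑[(2E,4E)‑5‑bromopenta‑2,4‑dienoyl]‑5‑hydroxypiperidin‑2‑one (racemic)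
Conditions: HF·pyridine, pyridine, THF, 0 °C
Reagents that add atoms: none
Why: Acidic fluoride cleaves the secondary triethylsilyl ether under conditions that leave the imide and the vinyl bromide alone.

Step 22
Reactants: 30 1‑[(2E,4E)‑5‑bromopenta‑2,4‑dienoyl]‑5‑hydroxypiperidin‑2‑one
Product: 31 1‑[(2E,4E)‑5‑bromopenta‑2,4‑dienoyl]piperidine‑2,5‑dione
Conditions: Dess–Martin periodinane, CH2Cl2, rt
Reagents that add atoms: none
Why: Dess–Martin oxidation gives the ketone under non‑basic conditions, so the base‑labile α‑imido ketone is not enolised.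

Step 23
Reactants: 22 (2E,4E,6R)‑N‑[(3S,4S)‑6‑oxo‑3,4‑bis(triethylsilyloxy)‑3‑[(E)‑2‑(tributylstannyl)vinyl]cyclohex‑1‑en‑1‑yl]‑2,4,6‑trimethyldeca‑2,4‑dienamide; 31 1‑[(2E,4E)‑5‑bromopenta‑2,4‑dienoyl]piperidine‑2,5‑dione
Product: 32 (2E,4E,6R)‑N‑[(3R,4S)‑3‑[(1E,3E,5E)‑7‑(2,5‑dioxopiperidin‑1‑yl)‑7‑oxohepta‑1,3,5‑trien‑1‑yl]‑6‑oxo‑3,4‑bis(triethylsilyloxy)cyclohex‑1‑en‑1‑yl]‑2,4,6‑trimethyldeca‑2,4‑dienamide
Conditions: PdCl2(MeCN)2 (5 mol%), DMF, rt, dark
Reagents that add atoms: none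
Why: Stille coupling of vinylstannane and vinyl bromide proceeds with retention at both alkenes under neutral, base‑free conditions, so the all‑E triene forms and the keto imide survives.

Step 24
Reactants: 32 (2E,4E,6R)‑N‑[(3R,4S)‑3‑[(1E,3E,5E)‑7‑(2,5‑dioxopiperidin‑1‑yl)‑7‑oxohepta‑1,3,5‑trien‑1‑yl]‑6‑oxo‑3,4‑bis(triethylsilyloxy)cyclohex‑1‑en‑1‑yl]‑2,4,6‑trimethyldeca‑2,4‑dienamide
Product: 33 4,5‑bis‑O‑triethylsilyl ether of the target
Conditions: KHMDS (1.2 equiv), THF, −78 → −20 °C; AcOH (2 equiv), −78 °C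
Reagents that add atoms: none
Why: Proposed new method: KHMDS removes a proton from the piperidinedione CH2 that lies between the ketone and the imide nitrogen (the most acidic C–H of 32), and the enolate carbon adds across nitrogen to the ring imide carbonyl (3‑exo‑trig, giving a 6‑azabicyclo[3.1.0]hexanolate) whose C–N bond then breaks, so the lactam carbonyl migrates from N to C and the cyclopentane ring closes by a transannular 1,3 C–C bond formation, a 6→5 ring contraction. The closest known reaction type is the base‑induced transannular rearrangement of N‑acyl‑activated 2,5‑diketopiperazines to 3‑aminopyrrolidine‑2,4‑diones, within the wider family of anionic N→C 1,2‑acyl shifts; here a ketone enolate replaces the lactam enolate and the trienoyl group itself is the N‑activator that ends as the amide. No stereocentre is formed, because the nitrogen‑bearing ring carbon becomes the sp2 centre of the enolised dione, and the existing centres are not adjacent to any site that is deprotonated. The step needs attack on the ring carbonyl and not on the exocyclic one: the ring carbonyl is a saturated imide carbonyl whereas the exocyclic one is deactivated by conjugation with the triene, and collapse along the ring pathway expels the better stabilised conjugated amide anion. It also needs the core to stay intact: only about one equivalent of a non‑nucleophilic base is used at low temperature, the α‑imido ketone should be more acidic than the C6 methylene of the β‑silyloxy ketone, and the product should be drained irreversibly as the potassium salt of the vinylogous acid until the acetic acid quench.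

Step 25
Reactants: 33 4,5‑bis‑O‑triethylsilyl ether of the target
Product: 34 (2E,4E,6R)‑N‑[(3R,4S)‑3,4‑dihydroxy‑3‑[(1E,3E,5E)‑7‑[(2‑hydroxy‑5‑oxocyclopent‑1‑en‑1‑yl)amino]‑7‑oxohepta‑1,3,5‑trien‑1‑yl]‑6‑oxocyclohex‑1‑en‑1‑yl]‑2,4,6‑trimethyldeca‑2,4‑dienamide (target)
Conditions: HF·pyridine, pyridine, THF, 0 °C → rt
Reagents that add atoms: none
Why: Buffered acidic fluoride removes both triethylsilyl ethers under conditions that polyene amides, the β‑hydroxy ketone and the vinylogous acid should tolerate.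

**Compound list**

1 | (R)‑4‑benzyloxazolidin‑2‑one | O=C1N[C@H](Cc2ccccc2)CO1 | starting material
2 | hexanoyl chloride | CCCCCC(Cl)=O | starting material
3 | (R)‑4‑benzyl‑3‑hexanoyloxazolidin‑2‑one | CCCCCC(=O)N1[C@H](Cc2ccccc2)COC1=O | intermediate
4 | (R)‑4‑benzyl‑3‑[(2R)‑2‑methylhexanoyl]oxazolidin‑2‑one | CCCC[C@@H](C)C(=O)N1[C@H](Cc2ccccc2)COC1=O | intermediate
5 | (R)‑2‑methylhexan‑1‑ol | CCCC[C@@H](C)CO | intermediate
6 | (R)‑2‑methylhexanal | CCCC[C@@H](C)C=O | intermediate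
7 | ethyl (2E,4R)‑2,4‑dimethyloct‑2‑enoate | CCCC[C@@H](C)/C=C(\C)C(=O)OCC | intermediate
8 | (2E,4R)‑2,4‑dimethyloct‑2‑en‑1‑ol | CCCC[C@@H](C)/C=C(\C)CO | intermediate
9 | (2E,4R)‑2,4‑dimethyloct‑2‑enal | CCCC[C@@H](C)/C=C(\C)C=O | intermediate
10 | ethyl (2E,4E,6R)‑2,4,6‑trimethyldeca‑2,4‑dienoate | CCCC[C@@H](C)/C=C(C)/C=C(\C)C(=O)OCC | intermediate
11 | (2E,4E,6R)‑2,4,6‑trimethyldeca‑2,4‑dienamide | CCCC[C@@H](C)/C=C(C)/C=C(\C)C(N)=O | intermediate
12 | 4,4‑dimethoxycyclohexa‑2,5‑dien‑1‑one | COC1(OC)C=CC(=O)C=C1 | starting material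
13 | ethynyltrimethylsilane | C#C[Si](C)(C)C | starting material
14 | 4,4‑dimethoxy‑1‑[(trimethylsilyl)ethynyl]cyclohexa‑2,5‑dien‑1‑ol | COC1(OC)C=CC(O)(C#C[Si](C)(C)C)C=C1 | intermediate
15 | 4‑hydroxy‑4‑[(trimethylsilyl)ethynyl]cyclohexa‑2,5‑dien‑1‑one | O=C1C=CC(O)(C#C[Si](C)(C)C)C=C1 | intermediate
16 | (2R,3aS,7aS)‑2‑isopropyl‑7a‑[(trimethylsilyl)ethynyl]‑3a,7a‑dihydro‑1,3‑benzodioxol‑5(4H)‑one | O=C1C=C[C@@]2(C#C[Si](C)(C)C)O[C@H](C(C)C)O[C@H]2C1 | intermediate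
17 | (2R,3aS,7aS)‑6‑iodo‑2‑isopropyl‑7a‑[(trimethylsilyl)ethynyl]‑3a,7a‑dihydro‑1,3‑benzodioxol‑5(4H)‑one | O=C1C(I)=C[C@@]2(C#C[Si](C)(C)C)O[C@H](C(C)C)O[C@H]2C1 | intermediate
18 | (2E,4E,6R)‑N‑[(2R,3aS,7aS)‑2‑isopropyl‑5‑oxo‑7a‑[(trimethylsilyl)ethynyl]‑3a,4,5,7a‑tetrahydro‑1,3‑benzodioxol‑6‑yl]‑2,4,6‑trimethyldeca‑2,4‑dienamide | CCCC[C@@H](C)/C=C(C)/C=C(\C)C(=O)NC1=C[C@@]2(C#C[Si](C)(C)C)O[C@H](C(C)C)O[C@H]2CC1=O | intermediate
19 | (2E,4E,6R)‑N‑[(2R,3aS,7aS)‑7a‑ethynyl‑2‑isopropyl‑5‑oxo‑3a,4,5,7a‑tetrahydro‑1,3‑benzodioxol‑6‑yl]‑2,4,6‑trimethyldeca‑2,4‑dienamide | CCCC[C@@H](C)/C=C(C)/C=C(\C)C(=O)NC1=C[C@@]2(C#C)O[C@H](C(C)C)O[C@H]2CC1=O | intermediate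
20 | (2E,4E,6R)‑N‑[(3S,4S)‑3‑ethynyl‑3,4‑dihydroxy‑6‑oxocyclohex‑1‑en‑1‑yl]‑2,4,6‑trimethyldeca‑2,4‑dienamide | CCCC[C@@H](C)/C=C(C)/C=C(\C)C(=O)NC1=C[C@](O)(C#C)[C@@H](O)CC1=O | intermediate
21 | (2E,4E,6R)‑N‑[(3S,4S)‑3‑ethynyl‑6‑oxo‑3,4‑bis(triethylsilyloxy)cyclohex‑1‑en‑1‑yl]‑2,4,6‑trimethyldeca‑2,4‑dienamide | CCCC[C@@H](C)/C=C(C)/C=C(\C)C(=O)NC1=C[C@](O[Si](CC)(CC)CC)(C#C)[C@@H](O[Si](CC)(CC)CC)CC1=O | intermediate
22 | (2E,4E,6R)‑N‑[(3S,4S)‑6‑oxo‑3,4‑bis(triethylsilyloxy)‑3‑[(E)‑2‑(tributylstannyl)vinyl]cyclohex‑1‑en‑1‑yl]‑2,4,6‑trimethyldeca‑2,4‑dienamide | CCCC[C@@H](C)/C=C(C)/C=C(\C)C(=O)NC1=C[C@](O[Si](CC)(CC)CC)(/C=C/[Sn](CCCC)(CCCC)CCCC)[C@@H](O[Si](CC)(CC)CC)CC1=O | intermediate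
23 | glutaconaldehyde potassium salt | [K+].[O-]/C=C/C=C/C=O | starting material
24 | (2E,4E)‑5‑bromopenta‑2,4‑dienal | O=C/C=C/C=C/Br | intermediate
25 | (2E,4E)‑5‑bromopenta‑2,4‑dienoic acid | OC(=O)/C=C/C=C/Br | intermediate
26 | (2E,4E)‑5‑bromopenta‑2,4‑dienoyl chloride | ClC(=O)/C=C/C=C/Br | intermediate
27 | 5‑hydroxypiperidin‑2‑one (racemic) | OC1CCC(=O)NC1 | starting material
28 | 5‑(triethylsilyloxy)piperidin‑2‑one (racemic) | CC[Si](CC)(CC)OC1CCC(=O)NC1 | intermediate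
29 | 1‑[(2E,4E)‑5‑bromopenta‑2,4‑dienoyl]‑5‑(triethylsilyloxy)piperidin‑2‑one (racemic) | CC[Si](CC)(CC)OC1CCC(=O)N(C1)C(=O)/C=C/C=C/Br | intermediate
30 | 1‑[(2E,4E)‑5‑bromopenta‑2,4‑dienoyl]‑5‑hydroxypiperidin‑2‑one (racemic) | OC1CCC(=O)N(C1)C(=O)/C=C/C=C/Br | intermediate
31 | 1‑[(2E,4E)‑5‑bromopenta‑2,4‑dienoyl]piperidine‑2,5‑dione | O=C1CCC(=O)N(C1)C(=O)/C=C/C=C/Br | intermediate
32 | (2E,4E,6R)‑N‑[(3R,4S)‑3‑[(1E,3E,5E)‑7‑(2,5‑dioxopiperidin‑1‑yl)‑7‑oxohepta‑1,3,5‑trien‑1‑yl]‑6‑oxo‑3,4‑bis(triethylsilyloxy)cyclohex‑1‑en‑1‑yl]‑2,4,6‑trimethyldeca‑2,4‑dienamide | CCCC[C@@H](C)/C=C(C)/C=C(\C)C(=O)NC1=C[C@](O[Si](CC)(CC)CC)(/C=C/C=C/C=C/C(=O)N2CC(=O)CCC2=O)[C@@H](O[Si](CC)(CC)CC)CC1=O | intermediate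
33 | 4,5‑bis‑O‑triethylsilyl ether of the target | CCCC[C@@H](C)/C=C(C)/C=C(\C)C(=O)NC1=C[C@](O[Si](CC)(CC)CC)(/C=C/C=C/C=C/C(=O)NC2=C(O)CCC2=O)[C@@H](O[Si](CC)(CC)CC)CC1=O | intermediate
34 | (2E,4E,6R)‑N‑[(3R,4S)‑3,4‑dihydroxy‑3‑[(1E,3E,5E)‑7‑[(2‑hydroxy‑5‑oxocyclopent‑1‑en‑1‑yl)amino]‑7‑oxohepta‑1,3,5‑trien‑1‑yl]‑6‑oxocyclohex‑1‑en‑1‑yl]‑2,4,6‑trimethyldeca‑2,4‑dienamide | CCCC[C@@H](C)/C=C(C)/C=C(\C)C(=O)NC1=C[C@](O)(/C=C/C=C/C=C/C(=O)NC2=C(O)CCC2=O)[C@@H](O)CC1=O | target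

**Step count and risks**

Total step count: 25. Longest linear sequence: 15 steps (steps 1–7, 11–15, 23–25).

Steps most likely to fail:

1. Step 24 (Proposed new method). The enolate may transfer the exocyclic trienoyl group from N to C instead of attacking the ring carbonyl, or the base may enolise the cyclohexenone and expel the β‑silyloxy group. The fallback uses known chemistry and sets out from acid chloride 26 and stannane 22. Cyclopentane‑1,3‑dione is nitrated (fuming HNO3) to 2‑nitrocyclopentane‑1,3‑dione F1, which is hydrogenated (H2, Pd/C, HCl, MeOH) to 2‑amino‑3‑hydroxycyclopent‑2‑en‑1‑one hydrochloride F2. N‑Acylation of F2 by 26 (Et3N, CH2Cl2) should give (2E,4E)‑5‑bromo‑N‑(2‑hydroxy‑5‑oxocyclopent‑1‑en‑1‑yl)penta‑2,4‑dienamide F3. Stille coupling of F3 with 22 (PdCl2(MeCN)2, DMF, rt) should give 33, where the route is rejoined before step 25; in this variant the five‑membered ring is bought and not closed.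

2. Step 9. Enantioselection may be poor, or product inhibition may stall the hemiacetal oxa‑Michael closure with the small alkynyl quinol. The fallback sets out from 15 and replaces the acid‑catalysed acetal cascade by a boron‑tethered oxa‑Michael addition under bifunctional base/hydrogen‑bond catalysis. Phenylboronic acid and a cinchona‑derived amine–thiourea catalyst should convert 15 into (3aS,7aS)‑2‑phenyl‑7a‑[(trimethylsilyl)ethynyl]‑3a,7a‑dihydro‑1,3,2‑benzodioxaborol‑5(4H)‑one F4. Transesterification with pinacol releases (4S,5S)‑4,5‑dihydroxy‑4‑[(trimethylsilyl)ethynyl]cyclohex‑2‑en‑1‑one F5. Acetalisation of F5 with 1,1‑dimethoxy‑2‑methylpropane (PPTS, CH2Cl2) should give 16 with the isopropyl group in the thermodynamically preferred exo position, rejoining the route before step 10.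

3. Step 11. The base needed for the C–N coupling may open the dioxolane by retro‑oxa‑Michael reaction, and the hindered dienamide may couple slowly. The fallback sets out from iodoenone 17 and ester 10; it introduces nitrogen as a small carbamate and attaches the side chain by N‑acylation. Pd‑catalysed coupling of 17 with tert‑butyl carbamate (Pd2(dba)3, Xantphos, Cs2CO3, dioxane, 40 °C) should give tert‑butyl N‑[(2R,3aS,7aS)‑2‑isopropyl‑5‑oxo‑7a‑[(trimethylsilyl)ethynyl]‑3a,4,5,7a‑tetrahydro‑1,3‑benzodioxol‑6‑yl]carbamate F6. Anhydrous HCl in dioxane then gives (2R,3aS,7aS)‑6‑amino‑2‑isopropyl‑7a‑[(trimethylsilyl)ethynyl]‑3a,7a‑dihydro‑1,3‑benzodioxol‑5(4H)‑one hydrochloride F7. Ester 10 is saponified (LiOH, THF/H2O) to (2E,4E,6R)‑2,4,6‑trimethyldeca‑2,4‑dienoic acid F8 and converted with oxalyl chloride into (2E,4E,6R)‑2,4,6‑trimethyldeca‑2,4‑dienoyl chloride F9. F9 acylates F7 (pyridine, CH2Cl2, 0 °C) to give 18, rejoining the route before step 12.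

Further compounds
F1 | step 24 | 2‑nitrocyclopentane‑1,3‑dione | O=C1CCC(=O)C1[N+](=O)[O-]
F2 | step 24 | 2‑amino‑3‑hydroxycyclopent‑2‑en‑1‑one hydrochloride | NC1=C(O)CCC1=O.Cl
F3 | step 24 | (2E,4E)‑5‑bromo‑N‑(2‑hydroxy‑5‑oxocyclopent‑1‑en‑1‑yl)penta‑2,4‑dienamide | O=C(/C=C/C=C/Br)NC1=C(O)CCC1=O
F4 | step 9 | (3aS,7aS)‑2‑phenyl‑7a‑[(trimethylsilyl)ethynyl]‑3a,7a‑dihydro‑1,3,2‑benzodioxaborol‑5(4H)‑one | O=C1C=C[C@@]2(C#C[Si](C)(C)C)OB(c3ccccc3)O[C@H]2C1
F5 | step 9 | (4S,5S)‑4,5‑dihydroxy‑4‑[(trimethylsilyl)ethynyl]cyclohex‑2‑en‑1‑one | O=C1C=C[C@](O)(C#C[Si](C)(C)C)[C@@H](O)C1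
F6 | step 11 | tert‑butyl N‑[(2R,3aS,7aS)‑2‑isopropyl‑5‑oxo‑7a‑[(trimethylsilyl)ethynyl]‑3a,4,5,7a‑tetrahydro‑1,3‑benzodioxol‑6‑yl]carbamate | CC(C)(C)OC(=O)NC1=C[C@@]2(C#C[Si](C)(C)C)O[C@H](C(C)C)O[C@H]2CC1=O
F7 | step 11 | (2R,3aS,7aS)‑6‑amino‑2‑isopropyl‑7a‑[(trimethylsilyl)ethynyl]‑3a,7a‑dihydro‑1,3‑benzodioxol‑5(4H)‑one hydrochloride | Cl.NC1=C[C@@]2(C#C[Si](C)(C)C)O[C@H](C(C)C)O[C@H]2CC1=O
F8 | step 11 | (2E,4E,6R)‑2,4,6‑trimethyldeca‑2,4‑dienoic acid | CCCC[C@@H](C)/C=C(C)/C=C(\C)C(=O)O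
F9 | step 11 | (2E,4E,6R)‑2,4,6‑trimethyldeca‑2,4‑dienoyl chloride | CCCC[C@@H](C)/C=C(C)/C=C(\C)C(Cl)=O
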